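(The data are simulated on assumed constants; noise was put on by code.)

Start with the easy step. The electrophile is the limiting reagent, 0.39 M against 1.17 M of nucleophile, so you ask how fast it runs down. The flask in question is the south run carried on to 10 d.

| setting | south | east | flask |
|---|---|---|---|
| electrophile | 0.39 M | 0.39 M | 0.39 M |
| nucleophile | 1.17 M | 0.78 M | 1.17 M |
| free base | 0.585 M | 0.585 M | 0.585 M |
| protic impurity | 0.39 M | 0.39 M | 0.390 M |
| remark | the very flask that is asked about, followed so far | run made earlier |  |
| time |  |  | 10 d |

| run | time / d | electrophile / % | target / % |
|---|---|---|---|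
| south | 0.333 | 84.0 | 13.3 |
| south | 1.04 | 61.7 | 32.1 |
| south | 1.67 | 48.7 | 42.4 |
| south | 3.00 | 31.9 | 56.4 |
| south | 4.00 | 22.8 | 63.1 |
| east | 0.833 | 77.3 | 19.4 |
| east | 2.50 | 52.2 | 39.0 |
| east | 5.00 | 34.6 | 53.1 |
| east | 8.00 | 22.9 | 62.0 |
| east | 10.0 | 17.7 | 66.0 |

(scatter of a reading: 0.5 percentage points)

- part of the electrophile that has reacted at 10 d
- share of the unused nucleophile that is free and not bound as protonated nucleophile, at 10 d

- the earlier runs do not show how much of nucleophile is bound; that part of a forecast is a guess

Here is the odd thing. South fell to 22.8% of its electrophile in 4.00 d, while east took 8.00 d to reach 22.9%. South had 1.50 times east's nucleophile, yet ran 2.00 times as fast.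

My reckoning clears this up. Suppose the rate follows the working nucleophile, c(nucleophile) charged less a part used or bound. At equal electrophile left, equal nucleophile has been used, and base and impurity charges match, so take that part as equal in both runs. South's working amount must then be 2.00 times east's, which gives a held-back nucleophile, averaged over the run, of 0.390 M. South thus worked with 0.780 M, and its fall in electrophile gives 0.474 /M/d per working nucleophile. Held steady, that puts 97.5% reacted at 10 d, above the forecast's range, though the reaction goes on using nucleophile.

The forecast says 96% reacted (94.5% to 97.2%) and 67% free (55% to 80%), reasoning that “nucleophile is increasingly protonated”.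

The flask gives 94.7% reacted, close to the low end of the forecast's range, and 63.4% free, inside its range.

    protic impurity + free base → quenched reagent (k = 0.0130 /M/h)
    acid set free + free base ⇌ salt of the base (K = 3700 /M, k = 0.340 /M/h)
    electrophile + nucleophile → acid set free + target (k = 0.0190 /M/h)
    target ⇌ isomer of the product (K = 0.220, k = 0.0620 /h)
    electrophile + acid set free → side product (k = 0.0680 /M/h)
    nucleophile + acid set free ⇌ protonated nucleophile, settled at all times (K = 180 /M)

At 1.46 d the flask's electrophile went by the nucleophile step 190 times faster than to side product. With 0.474 /M/d, the 5.3% left in the flask means 0.620 M of working nucleophile on average, below 0.780 M. The neighbour charged with 0.29 M, less than 0.390 M, still reached 45.6% reacted, which means 0.128 M working.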